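## The problem

The target (26) is a 2,3-dihydrobenzofuran: benzene ring A (C3a, C4–C7, C7a) is fused to dihydrofuran ring B (O1, C2, C3). C2 is bonded to the fully substituted carbinol carbon C1' of cyclohexane ring C, C3 bears a hydroxymethyl group, C5 a 3-hydroxypropyl chain and C7 a methoxy group. Five stereocentres must be set: C2 (S) and C3 (R), trans across ring B, and C1' (S), C3' (S), C4' (S) in ring C, where the 3'-hydroxyl is cis to the 1'-hydroxyl and trans to the 4'-methoxy group. C2 and C3 have no resident centre to lean on and must be introduced absolutely. C2, with O1 beside it, can then steer a nucleophile onto a C1' carbonyl, and the C1' hydroxyl can deliver an oxidant to one face of a C3'=C4' alkene, from which the 3'/4' pair follows by anti opening. The weak points are C2 once it stands alpha to a carbonyl group (epimerisable, although trans is the stable arrangement), the electron-rich ring A with its benzylic C3–H (oxidants), the tertiary carbinol beside an epoxide late in the route (strong acid), and two primary hydroxyls that must stay masked to the end. The feature that opens the route is the pattern of ring A: C7a (oxygen), C7 (methoxy), C6 (hydrogen) and C5 (alkyl) are C3, C4, C5 and C6 of a 3-alkoxy-4-methoxy-6-alkyl-2-pyrone, and the missing carbons C3a and C4 are a vinyl group on C3 of the O1–C2–C3 arm. Such a pyrone holds diene and dienophile three atoms apart, so one cycloaddition can close ring B and the carbocycle that becomes ring A.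

## Retrosynthesis

**Ring C oxygens (26 ⇒ 25 ⇒ 24).** The C4'–OMe and C3'–O bonds are traced to one epoxide. 26 should come from the cis-epoxy alcohol 25 by acid methanolysis, which also frees the two primary alcohols, and 25 from cyclohexenol 24 by oxygen delivery from the C1' hydroxyl. Compared with bringing C3' and C4' in as preformed centres, this lets one resident centre set two others; 24 has three stereocentres instead of five. The forward steps must put the epoxide cis to the 1'-hydroxyl and open it at C4', not C3'. Both follow from the half-chair in which the large C2 substituent is equatorial and the hydroxyl axial.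

**Ring C closure (24 ⇒ 23).** The C3'=C4' bond is cut by ring-closing metathesis, giving the acyclic diene carbinol 23 with an allyl and a but-3-enyl arm on C1'. Closing at the alkene rather than at C1' leaves the carbinol centre to be made in an open chain, where C2 can control it, and puts the alkene where the two oxygens are needed. The forward reaction only has to tolerate a free tertiary alcohol.

**C1' (23 ⇒ 22 ⇒ 21 ⇒ 20).** The C1'–C2' bond (allyl) is cut first and the C1'–C6' bond (butenyl) second, leading through ketone 22 and Weinreb amide 21 to ester 20. The order is not free. With the butenyl arm on the ketone and the allyl group arriving on a chelate between the carbonyl oxygen and O1, the nucleophile enters from the C2–H side and C1' becomes S; the opposite order under the same control would give the epimer. 20 has only C2 and C3 as stereocentres. The forward step needs a Lewis acid that really bridges the ketone and the aryl ether oxygen.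

**Rings A and B (20 ⇒ 17), the key cut.** The C3a–C7a and C4–C5 bonds are cut, and with them ring B and the six-membered carbocycle. 20 is traced through dihydroarene 19 and bridged lactone 18 to pyrone 17. Cutting O1–C2 or C3–C3a on a finished arene would create C2 or C3 during ring closure; here both are set in the open chain and the step makes only carbons that end up sp2. 17 is monocyclic and is assembled from two small pieces. The forward reaction must outrun decomposition and C2 epimerisation, expel the lactone bridge, and be followed by a clean dehydrogenation.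

**Ether bond (17 ⇒ 7 + 16).** The O1–C2 bond is cut into hydroxypyrone 7 and hydroxy ester 16, joined with inversion at C2. A trans ring B requires the pyrone oxygen and the silyloxymethyl group of 17 to be anti (2S,3R), so 16 must be the syn (2R,3R) isomer. Making this bond before the C2–C3 bond, by rearranging a pyronyloxyacetate, would expose the pyrone to strong base; finishing the halves separately avoids that.

**Pyrone (7 ⇒ 5 ⇒ 4 ⇒ 3 + 2; 2 ⇒ 1).** The C3–O bond of 7 is traced through bromide 5 to pyrone 4, and the side chain of 4 is cut between its first and second carbon into pyrone 3 and iodide 2 (from 1). Each step uses the innate reactivity of the ring: the acidic 6-methyl group and the nucleophilic C3.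

**Hydroxy ester (16 ⇒ 15 ⇒ 13 ⇒ 12 ⇒ 11 ⇒ 10 ⇒ 9 ⇒ 8).** The C3–vinyl bond is cut by epoxide opening, and both centres are traced to the Sharpless epoxide 10 of the (E)-allylic alcohol 9, made from diol 8. An ester-enolate Claisen rearrangement of a glycolate would also build C2–C3, but it gives a racemate, and through the chelated enolate a (Z)-allylic ester gives the anti acid, not the syn acid needed for an inverting etherification. In the epoxide route the carbinol carbon keeps its configuration and the vinyl-bearing carbon is inverted, which gives the syn (2R,3R) pattern of 11 directly. The price is the protecting-group exchange 11 ⇒ 12 ⇒ 13 and the oxidation 13 ⇒ 15.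

## Roads not taken

**Alternative 1:** The cut runs through ring C. C1'–C2' and C5'–C6' are formed by a [4+2] cycloaddition of diene A3 to the exocyclic alkene of the tert-butyl dioxolanone A2, giving spiro lactone A1 with C1' set by the acetal centre and the lactone carbonyl standing for C2. Its merit is real: C1' is fixed by a rigid auxiliary, independently of any chelation model, and this is better than the C1' control of the chosen plan. Its weakness is everything after A1. C2 must be joined to C3 and to a separately made ring A next to a fully substituted carbon, and C2 and C3 must be set relative to C1' with no obvious control element. The 3'/4' oxygens still have to be introduced as in the chosen plan. A3 is also an unactivated diene and will need forcing conditions. Against the better C1' control, the chosen plan sets C2 and C3 absolutely before the key step, builds the full ring A pattern in one operation, and has a mirror-image fallback for C1'.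

**Alternative 2:** The cut is C2–C3 of ring B. Diazo ester A5, made by joining a finished ring C to the arene through an ether, would lose nitrogen on a chiral dirhodium carboxylate catalyst and insert into one hydrogen of the O1–CH2 group to give the cis ester A4. This road is shorter and more convergent than the chosen one, and both ester groups of A4 would fall to the two primary alcohols in one hydride reduction. Its weak points are these. The C–H bond sits beside a fully substituted silyloxy carbon and competes with the ethyl C–H bonds of the silyl group and with ring C–H bonds. The catalyst must override three resident stereocentres. A4 is cis and needs epimerisation at C3 to reach the trans series. The chosen plan is longer, but the trans relationship is fixed in an open chain by reliable reactions and no site selectivity among C–H bonds is needed.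

**Alternative 3:** The cuts are C3–C3a and O1–C2. Palladium-catalysed heteroannulation of iodophenol A7 with diene A8 would give the 2-cyclohexenyl dihydrobenzofuran A6, and the C1' hydroxyl would follow by directed epoxidation and reductive opening. This is the most convergent plan: ring A comes from the aromatic pool and ring C arrives with C3' and C4' in place. The trans arrangement is also the natural outcome of an (E)-diene. The difficulty is absolute control: C2 and C3 are created together with only the remote C3'/C4' centres of A8 to bias the face, so a chiral ligand would have to do the work on a trisubstituted, unsymmetrical diene. It is also unclear which diene terminus accepts the aryl group. The chosen plan spends more steps, but its C2/C3 configuration comes from a Sharpless epoxidation and is not at stake in the key step.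

Key step: step 13

Assumption: (E)-but-2-ene-1,4-diol (8) is taken as a commercial material; otherwise it is one hydride reduction away from but-2-yne-1,4-diol.

Abbreviations: TBS = tert-butyldimethylsilyl, PMB = 4-methoxybenzyl, DDQ = 2,3-dichloro-5,6-dicyano-1,4-benzoquinone, DIAD = diisopropyl azodicarboxylate, TEMPO = 2,2,6,6-tetramethylpiperidin-1-oxyl.

## Route

Step 1
Reactants: 1 2-iodoethanol
Product: 2 tert-butyl(2-iodoethoxy)dimethylsilane
Conditions: TBSCl, imidazole, CH2Cl2, 0 °C to rt
Reagents that add atoms: tert-butyldimethylsilyl chloride, CC(C)(C)[Si](C)(C)Cl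
Why: Imidazole-promoted silylation of a primary alcohol; the neutral conditions leave the iodide untouched.

Step 2
Reactants: 3 4-methoxy-6-methyl-2H-pyran-2-one; 2 tert-butyl(2-iodoethoxy)dimethylsilane
Product: 4 6-{3-[(tert-butyldimethylsilyl)oxy]propyl}-4-methoxy-2H-pyran-2-one
Conditions: LiN(iPr)2, THF, −78 °C; then 2, HMPA, −78 to −20 °C
Reagents that add atoms: none
Why: Deprotonation of the 6-methyl group gives the extended lithium enolate of the pyrone, which should be alkylated at the exocyclic carbon by the primary iodide (vinylogous enolate alkylation); HMPA offsets the sluggishness of a beta-silyloxy iodide.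

Step 3
Reactants: 4 6-{3-[(tert-butyldimethylsilyl)oxy]propyl}-4-methoxy-2H-pyran-2-one
Product: 5 3-bromo-6-{3-[(tert-butyldimethylsilyl)oxy]propyl}-4-methoxy-2H-pyran-2-one
Conditions: NBS, MeCN, 0 °C to rt, dark
Reagents that add atoms: N-bromosuccinimide, O=C1CCC(=O)N1Br
Why: Electrophilic bromination; C3 lies between the carbonyl group and the methoxy-bearing C4 and is the most nucleophilic ring carbon, and the polar medium in the dark suppresses radical bromination of the side chain.

Step 4
Reactants: 5 3-bromo-6-{3-[(tert-butyldimethylsilyl)oxy]propyl}-4-methoxy-2H-pyran-2-one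
Product: 7 6-{3-[(tert-butyldimethylsilyl)oxy]propyl}-3-hydroxy-4-methoxy-2H-pyran-2-one, via pinacol boronate 6 (not isolated)
Conditions: B2pin2, KOAc, Pd(dppf)Cl2 (5 mol%), 1,4-dioxane, 85 °C; then NaBO3·4H2O, THF/H2O, rt
Reagents that add atoms: sodium perborate tetrahydrate, [Na+].[O-]OB=O.O.O.O.O (hydroxyl oxygen); bis(pinacolato)diboron, CC1(C)OB(OC1(C)C)B1OC(C)(C)C(C)(C)O1 (its boron stays only in 6)
Why: Miyaura borylation of the vinylic bromide, then oxidative conversion of C–B into C–O with perborate, which is mild enough to leave the lactone closed; acidic work-up returns the enol 7.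

Step 5
Reactants: 8 (E)-but-2-ene-1,4-diol
Product: 9 (E)-4-[(4-methoxybenzyl)oxy]but-2-en-1-ol
Conditions: NaH (1 equiv), PMBCl (1 equiv), Bu4NI (cat.), THF/DMF, 0 °C to rt, diol in threefold excess
Reagents that add atoms: 4-methoxybenzyl chloride, COc1ccc(CCl)cc1
Why: Williamson etherification; the excess of the symmetrical diol biases the statistical mixture towards the mono-ether, and unreacted diol is removed with water.

Step 6
Reactants: 9 (E)-4-[(4-methoxybenzyl)oxy]but-2-en-1-ol
Product: 10 [(2S,3S)-3-{[(4-methoxybenzyl)oxy]methyl}oxiran-2-yl]methanol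
Conditions: Ti(OiPr)4 (10 mol%), L-(+)-diethyl tartrate (12 mol%), tBuOOH, 4 Å molecular sieves, CH2Cl2, −20 °C
Reagents that add atoms: tert-butyl hydroperoxide, CC(C)(C)OO
Why: Sharpless asymmetric epoxidation; with the L-(+)-tartrate an (E)-allylic alcohol is expected to give the (2S,3S)-epoxide, and this step is the source of all absolute configuration at the future C2 and C3.

Step 7
Reactants: 10 [(2S,3S)-3-{[(4-methoxybenzyl)oxy]methyl}oxiran-2-yl]methanol
Product: 11 (2R,3R)-2-ethenyl-4-[(4-methoxybenzyl)oxy]butane-1,3-diol
Conditions: CH2=CHMgBr (3 equiv), CuI (15 mol%), THF/Et2O, −40 to −15 °C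
Reagents that add atoms: vinylmagnesium bromide, C=C[Mg]Br
Why: Copper-catalysed SN2 opening of a 2,3-epoxy alcohol; attack at the carbon next to the free hydroxymethyl group is favoured because the neighbouring PMB-oxymethyl group deactivates the other carbon inductively, so the 1,3-diol should dominate. The attacked carbon (future C3) is inverted and the carbinol carbon (future C2) keeps its configuration, which gives the syn pattern.

Step 8
Reactants: 11 (2R,3R)-2-ethenyl-4-[(4-methoxybenzyl)oxy]butane-1,3-diol
Product: 12 (2R,3R)-3-{[(tert-butyldimethylsilyl)oxy]methyl}-1-[(4-methoxybenzyl)oxy]pent-4-en-2-ol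
Conditions: TBSCl (1.05 equiv), imidazole, CH2Cl2, −20 to 0 °C
Reagents that add atoms: tert-butyldimethylsilyl chloride, CC(C)(C)[Si](C)(C)Cl
Why: Selective silylation of the primary over the secondary hydroxyl on steric grounds; the secondary hydroxyl stays free for the later etherification.

Step 9
Reactants: 12 (2R,3R)-3-{[(tert-butyldimethylsilyl)oxy]methyl}-1-[(4-methoxybenzyl)oxy]pent-4-en-2-ol
Product: 13 (2R,3R)-3-{[(tert-butyldimethylsilyl)oxy]methyl}pent-4-ene-1,2-diol
Conditions: DDQ, CH2Cl2/pH 7 phosphate buffer (10:1), 0 °C
Reagents that add atoms: none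
Why: Oxidative cleavage of the PMB ether by DDQ; the wet, buffered medium favours hydrolysis of the oxocarbenium ion over acetal formation with the neighbouring hydroxyl, and the vinyl group and silyl ether are inert.

Step 10
Reactants: 13 (2R,3R)-3-{[(tert-butyldimethylsilyl)oxy]methyl}pent-4-ene-1,2-diol
Product: 15 (2R,3R)-3-{[(tert-butyldimethylsilyl)oxy]methyl}-2-hydroxypent-4-enoic acid, via hydroxy aldehyde 14 (not isolated)
Conditions: TEMPO (cat.), NaOCl (cat.), NaClO2, MeCN/phosphate buffer (pH 6.7), 25 °C
Reagents that add atoms: sodium chlorite, [Na+].[O-]Cl=O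
Why: TEMPO/chlorite oxidation of a primary alcohol through the aldehyde to the acid; the oxoammonium ion selects the primary carbinol, and the chlorite-rich buffered medium should take 14 on to the acid before glycol cleavage or epimerisation can set in.

Step 11
Reactants: 15 (2R,3R)-3-{[(tert-butyldimethylsilyl)oxy]methyl}-2-hydroxypent-4-enoic acid
Product: 16 methyl (2R,3R)-3-{[(tert-butyldimethylsilyl)oxy]methyl}-2-hydroxypent-4-enoate
Conditions: Me3SiCHN2, PhMe/MeOH (4:1), 0 °C
Reagents that add atoms: (trimethylsilyl)diazomethane, C[Si](C)(C)C=[N+]=[N-]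
Why: Methyl esterification with (trimethylsilyl)diazomethane under neutral conditions that spare the silyl ether and both stereocentres.

Step 12
Reactants: 16 methyl (2R,3R)-3-{[(tert-butyldimethylsilyl)oxy]methyl}-2-hydroxypent-4-enoate; 7 6-{3-[(tert-butyldimethylsilyl)oxy]propyl}-3-hydroxy-4-methoxy-2H-pyran-2-one
Product: 17 methyl (2S,3R)-3-{[(tert-butyldimethylsilyl)oxy]methyl}-2-[(6-{3-[(tert-butyldimethylsilyl)oxy]propyl}-4-methoxy-2-oxo-2H-pyran-3-yl)oxy]pent-4-enoate
Conditions: PPh3, DIAD, THF, 0 °C to rt
Reagents that add atoms: none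
Why: Mitsunobu etherification; the acidic enol 7 is a suitable pronucleophile and should displace the alpha-oxyphosphonium ester with inversion, turning (2R) into (2S). The pyrone oxygen and the silyloxymethyl group are then anti, the arrangement that becomes trans in ring B.

Step 13
Reactants: 17 methyl (2S,3R)-3-{[(tert-butyldimethylsilyl)oxy]methyl}-2-[(6-{3-[(tert-butyldimethylsilyl)oxy]propyl}-4-methoxy-2-oxo-2H-pyran-3-yl)oxy]pent-4-enoate
Product: 20 methyl (2S,3R)-3-{[(tert-butyldimethylsilyl)oxy]methyl}-5-{3-[(tert-butyldimethylsilyl)oxy]propyl}-7-methoxy-2,3-dihydro-1-benzofuran-2-carboxylate, via bridged lactone 18 (not isolated), via dihydroarene 19 (not isolated)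
Conditions: 1,2-Cl2C6H4 (0.01 M, degassed), 170 °C, sealed tube; cool to rt; DDQ (1.1 equiv), rt
Reagents that add atoms: none
Why: Heating should bring the vinyl group over the pyrone diene (C3=C4–C5=C6) in an intramolecular Diels–Alder reaction, the internal alkene carbon bonding to pyrone C3 (the C3a–C7a bond) and the terminal one to pyrone C6 (the C4–C5 bond) to give bridged lactone 18. A retro-[4+2] cycloreversion then expels CO2 irreversibly and leaves dihydroarene 19, from which DDQ removes the hydrogens on C3a and C4 (hydride abstraction, then proton loss) to give the benzene ring. The closest known reaction type is the intramolecular pyrone Diels–Alder/CO2-extrusion sequence of 2-pyrones carrying an alkene or alkyne on a three-atom heteroatom tether at C3, used for indolines and hydroindolines; only the oxygen tether is new. Ring B closes as the five-membered tether ring of the cycloaddition (O1–C2–C3 span the new C3a–C7a bond, a 5-exo arrangement at the vinyl group), and the carbocycle closes as the six-membered ring of the [4+2] process itself. No stereocentre is created that survives: C3a and the bridgeheads are erased, so the endo/exo course does not matter, and C2 and C3 are carried through from 17. The step needs regioselectivity, which the tether length secures because only the internal alkene carbon can reach pyrone C3, and it needs the cycloaddition to outrun epimerisation at C2, which the neutral, non-polar, base-free medium and the substitution at C2 and C3 (favouring the folded conformer) should secure. Chemoselective dehydrogenation rests on 19 being a far better hydride donor than the benzylic C3–H of 20, so one equivalent of DDQ at room temperature is used.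

Step 14
Reactants: 20 methyl (2S,3R)-3-{[(tert-butyldimethylsilyl)oxy]methyl}-5-{3-[(tert-butyldimethylsilyl)oxy]propyl}-7-methoxy-2,3-dihydro-1-benzofuran-2-carboxylate
Product: 22 1-[(2S,3R)-3-{[(tert-butyldimethylsilyl)oxy]methyl}-5-{3-[(tert-butyldimethylsilyl)oxy]propyl}-7-methoxy-2,3-dihydro-1-benzofuran-2-yl]pent-4-en-1-one, via Weinreb amide 21 (not isolated)
Conditions: MeNH(OMe)·HCl, iPrMgCl, THF, −20 °C; then CH2=CHCH2CH2MgBr, −20 to 0 °C; aq. NH4Cl
Reagents that add atoms: but-3-enylmagnesium bromide, C=CCC[Mg]Br; N,O-dimethylhydroxylamine hydrochloride, CNOC.Cl (its atoms stay only in 21)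
Why: Weinreb ketone synthesis in one flask: the magnesium amide converts the ester into 21, and the Grignard reagent then stops at the chelated tetrahedral intermediate, which releases the ketone on work-up. Any base-induced equilibration at C2 is harmless because trans is the stable arrangement.

Step 15
Reactants: 22 1-[(2S,3R)-3-{[(tert-butyldimethylsilyl)oxy]methyl}-5-{3-[(tert-butyldimethylsilyl)oxy]propyl}-7-methoxy-2,3-dihydro-1-benzofuran-2-yl]pent-4-en-1-one
Product: 23 (4S)-4-[(2S,3R)-3-{[(tert-butyldimethylsilyl)oxy]methyl}-5-{3-[(tert-butyldimethylsilyl)oxy]propyl}-7-methoxy-2,3-dihydro-1-benzofuran-2-yl]octa-1,7-dien-4-ol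
Conditions: TiCl4 (1.2 equiv), CH2Cl2, −78 °C; then allyltrimethylsilane, −78 °C; NaHCO3 quench at −78 °C
Reagents that add atoms: allyltrimethylsilane, C=CC[Si](C)(C)C
Why: Chelation-controlled Hosomi–Sakurai allylation of an alpha-alkoxy ketone: TiCl4 should bridge the carbonyl oxygen and O1 (helped by the neighbouring C7 methoxy oxygen), holding C=O syn to C2–O1. The allylsilane then attacks through an open transition state from the C2–H side, away from C3, which sets C1' as S (Cram chelate model); low temperature and a cold quench protect the silyl ethers.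

Step 16
Reactants: 23 (4S)-4-[(2S,3R)-3-{[(tert-butyldimethylsilyl)oxy]methyl}-5-{3-[(tert-butyldimethylsilyl)oxy]propyl}-7-methoxy-2,3-dihydro-1-benzofuran-2-yl]octa-1,7-dien-4-ol
Product: 24 (1S)-1-[(2S,3R)-3-{[(tert-butyldimethylsilyl)oxy]methyl}-5-{3-[(tert-butyldimethylsilyl)oxy]propyl}-7-methoxy-2,3-dihydro-1-benzofuran-2-yl]cyclohex-3-en-1-ol
Conditions: second-generation Grubbs catalyst (H2IMes)(PCy3)Cl2Ru=CHPh (5 mol%), CH2Cl2 (5 mM), 40 °C
Reagents that add atoms: none
Why: Ring-closing metathesis of two terminal alkenes to an unstrained cyclohexene, driven by loss of ethene; free tertiary alcohols are tolerated, and C1' keeps its configuration because the allyl arm becomes C2' and the butenyl arm C6'.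

Step 17
Reactants: 24 (1S)-1-[(2S,3R)-3-{[(tert-butyldimethylsilyl)oxy]methyl}-5-{3-[(tert-butyldimethylsilyl)oxy]propyl}-7-methoxy-2,3-dihydro-1-benzofuran-2-yl]cyclohex-3-en-1-ol
Product: 25 (1S,3S,6R)-3-[(2S,3R)-3-{[(tert-butyldimethylsilyl)oxy]methyl}-5-{3-[(tert-butyldimethylsilyl)oxy]propyl}-7-methoxy-2,3-dihydro-1-benzofuran-2-yl]-7-oxabicyclo[4.1.0]heptan-3-ol
Conditions: VO(acac)2 (10 mol%), tBuOOH, CH2Cl2, 0 °C to rt
Reagents that add atoms: tert-butyl hydroperoxide, CC(C)(C)OO
Why: Hydroxyl-directed, vanadium-catalysed epoxidation of a homoallylic alcohol: with the bulky C2 substituent equatorial, the tertiary hydroxyl is axial and delivers the peroxide to its own face. This gives the cis-epoxy alcohol and fixes the C3' oxygen cis to the 1'-hydroxyl.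

Step 18
Reactants: 25 (1S,3S,6R)-3-[(2S,3R)-3-{[(tert-butyldimethylsilyl)oxy]methyl}-5-{3-[(tert-butyldimethylsilyl)oxy]propyl}-7-methoxy-2,3-dihydro-1-benzofuran-2-yl]-7-oxabicyclo[4.1.0]heptan-3-ol
Product: 26 (1S,3S,4S)-1-[(2S,3R)-3-(hydroxymethyl)-5-(3-hydroxypropyl)-7-methoxy-2,3-dihydro-1-benzofuran-2-yl]-4-methoxycyclohexane-1,3-diol
Conditions: (+)-10-camphorsulfonic acid (0.3 equiv), MeOH, 0 °C to rt
Reagents that add atoms: methanol, CO
Why: Acid-catalysed epoxide methanolysis by trans-diaxial (Fürst–Plattner) opening: in the half-chair with the C2 substituent equatorial, methanol attacks C4' anti to the epoxide oxygen, and C4' is also the carbon further from the electron-withdrawing carbinol. The 4'-methoxy group ends trans to the 3'-hydroxyl, which stays cis to the 1'-hydroxyl. The same acidic methanol solvolyses both primary silyl ethers, and the order of the two events does not matter.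

## Compound list

1 | 2-iodoethanol | OCCI | starting material
2 | tert-butyl(2-iodoethoxy)dimethylsilane | CC(C)(C)[Si](C)(C)OCCI | intermediate
3 | 4-methoxy-6-methyl-2H-pyran-2-one | COc1cc(C)oc(=O)c1 | starting material
4 | 6-{3-[(tert-butyldimethylsilyl)oxy]propyl}-4-methoxy-2H-pyran-2-one | COc1cc(CCCO[Si](C)(C)C(C)(C)C)oc(=O)c1 | intermediate
5 | 3-bromo-6-{3-[(tert-butyldimethylsilyl)oxy]propyl}-4-methoxy-2H-pyran-2-one | COc1cc(CCCO[Si](C)(C)C(C)(C)C)oc(=O)c1Br | intermediate
6 | 6-{3-[(tert-butyldimethylsilyl)oxy]propyl}-4-methoxy-3-(4,4,5,5-tetramethyl-1,3,2-dioxaborolan-2-yl)-2H-pyran-2-one | COc1cc(CCCO[Si](C)(C)C(C)(C)C)oc(=O)c1B1OC(C)(C)C(C)(C)O1 | intermediate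
7 | 6-{3-[(tert-butyldimethylsilyl)oxy]propyl}-3-hydroxy-4-methoxy-2H-pyran-2-one | COc1cc(CCCO[Si](C)(C)C(C)(C)C)oc(=O)c1O | intermediate
8 | (E)-but-2-ene-1,4-diol | OC/C=C/CO | starting material
9 | (E)-4-[(4-methoxybenzyl)oxy]but-2-en-1-ol | OC/C=C/COCc1ccc(OC)cc1 | intermediate
10 | [(2S,3S)-3-{[(4-methoxybenzyl)oxy]methyl}oxiran-2-yl]methanol | OC[C@@H]1O[C@H]1COCc1ccc(OC)cc1 | intermediate
11 | (2R,3R)-2-ethenyl-4-[(4-methoxybenzyl)oxy]butane-1,3-diol | O[C@@H](COCc1ccc(OC)cc1)[C@@H](CO)C=C | intermediate
12 | (2R,3R)-3-{[(tert-butyldimethylsilyl)oxy]methyl}-1-[(4-methoxybenzyl)oxy]pent-4-en-2-ol | O[C@@H](COCc1ccc(OC)cc1)[C@@H](CO[Si](C)(C)C(C)(C)C)C=C | intermediate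
13 | (2R,3R)-3-{[(tert-butyldimethylsilyl)oxy]methyl}pent-4-ene-1,2-diol | O[C@@H](CO)[C@@H](CO[Si](C)(C)C(C)(C)C)C=C | intermediate
14 | (2R,3R)-3-{[(tert-butyldimethylsilyl)oxy]methyl}-2-hydroxypent-4-enal | O[C@@H](C=O)[C@@H](CO[Si](C)(C)C(C)(C)C)C=C | intermediate
15 | (2R,3R)-3-{[(tert-butyldimethylsilyl)oxy]methyl}-2-hydroxypent-4-enoic acid | O[C@@H](C(=O)O)[C@@H](CO[Si](C)(C)C(C)(C)C)C=C | intermediate
16 | methyl (2R,3R)-3-{[(tert-butyldimethylsilyl)oxy]methyl}-2-hydroxypent-4-enoate | O[C@@H](C(=O)OC)[C@@H](CO[Si](C)(C)C(C)(C)C)C=C | intermediate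
17 | methyl (2S,3R)-3-{[(tert-butyldimethylsilyl)oxy]methyl}-2-[(6-{3-[(tert-butyldimethylsilyl)oxy]propyl}-4-methoxy-2-oxo-2H-pyran-3-yl)oxy]pent-4-enoate | O=c1oc(CCCO[Si](C)(C)C(C)(C)C)cc(OC)c1O[C@H](C(=O)OC)[C@@H](CO[Si](C)(C)C(C)(C)C)C=C | intermediate
18 | bridged Diels–Alder lactone: 3-oxo-2-oxabicyclo[2.2.2]oct-5-ene carrying the methoxy group on the alkene and the silyloxypropyl chain on the oxygen-bearing bridgehead, fused through the other bridgehead and the adjacent CH to the tetrahydrofuran ring (C2 and C3 as in 17, new centres unassigned) | O=C1OC2(CCCO[Si](C)(C)C(C)(C)C)C=C(OC)C13O[C@H](C(=O)OC)[C@@H](CO[Si](C)(C)C(C)(C)C)C3C2 | intermediate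
19 | methyl (2S,3R)-3-{[(tert-butyldimethylsilyl)oxy]methyl}-5-{3-[(tert-butyldimethylsilyl)oxy]propyl}-7-methoxy-2,3,3a,4-tetrahydro-1-benzofuran-2-carboxylate (C3a unassigned) | COC1=C2O[C@H](C(=O)OC)[C@@H](CO[Si](C)(C)C(C)(C)C)C2CC(CCCO[Si](C)(C)C(C)(C)C)=C1 | intermediate
20 | methyl (2S,3R)-3-{[(tert-butyldimethylsilyl)oxy]methyl}-5-{3-[(tert-butyldimethylsilyl)oxy]propyl}-7-methoxy-2,3-dihydro-1-benzofuran-2-carboxylate | COc1cc(CCCO[Si](C)(C)C(C)(C)C)cc2c1O[C@H](C(=O)OC)[C@H]2CO[Si](C)(C)C(C)(C)C | intermediate
21 | (2S,3R)-3-{[(tert-butyldimethylsilyl)oxy]methyl}-5-{3-[(tert-butyldimethylsilyl)oxy]propyl}-N,7-dimethoxy-N-methyl-2,3-dihydro-1-benzofuran-2-carboxamide | COc1cc(CCCO[Si](C)(C)C(C)(C)C)cc2c1O[C@H](C(=O)N(C)OC)[C@H]2CO[Si](C)(C)C(C)(C)C | intermediate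
22 | 1-[(2S,3R)-3-{[(tert-butyldimethylsilyl)oxy]methyl}-5-{3-[(tert-butyldimethylsilyl)oxy]propyl}-7-methoxy-2,3-dihydro-1-benzofuran-2-yl]pent-4-en-1-one | COc1cc(CCCO[Si](C)(C)C(C)(C)C)cc2c1O[C@H](C(=O)CCC=C)[C@H]2CO[Si](C)(C)C(C)(C)C | intermediate
23 | (4S)-4-[(2S,3R)-3-{[(tert-butyldimethylsilyl)oxy]methyl}-5-{3-[(tert-butyldimethylsilyl)oxy]propyl}-7-methoxy-2,3-dihydro-1-benzofuran-2-yl]octa-1,7-dien-4-ol | COc1cc(CCCO[Si](C)(C)C(C)(C)C)cc2c1O[C@H]([C@@](O)(CC=C)CCC=C)[C@H]2CO[Si](C)(C)C(C)(C)C | intermediate
24 | (1S)-1-[(2S,3R)-3-{[(tert-butyldimethylsilyl)oxy]methyl}-5-{3-[(tert-butyldimethylsilyl)oxy]propyl}-7-methoxy-2,3-dihydro-1-benzofuran-2-yl]cyclohex-3-en-1-ol | COc1cc(CCCO[Si](C)(C)C(C)(C)C)cc2c1O[C@H]([C@]1(O)CCC=CC1)[C@H]2CO[Si](C)(C)C(C)(C)C | intermediate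
25 | (1S,3S,6R)-3-[(2S,3R)-3-{[(tert-butyldimethylsilyl)oxy]methyl}-5-{3-[(tert-butyldimethylsilyl)oxy]propyl}-7-methoxy-2,3-dihydro-1-benzofuran-2-yl]-7-oxabicyclo[4.1.0]heptan-3-ol | COc1cc(CCCO[Si](C)(C)C(C)(C)C)cc2c1O[C@H]([C@]1(O)CC[C@H]3O[C@H]3C1)[C@H]2CO[Si](C)(C)C(C)(C)C | intermediate
26 | (1S,3S,4S)-1-[(2S,3R)-3-(hydroxymethyl)-5-(3-hydroxypropyl)-7-methoxy-2,3-dihydro-1-benzofuran-2-yl]-4-methoxycyclohexane-1,3-diol | COc1cc(CCCO)cc2c1O[C@H]([C@]1(O)CC[C@H](OC)[C@@H](O)C1)[C@H]2CO | target

## Step count and risks

Total step count: 18. Longest linear sequence: 14 steps (steps 5 to 18, from 8 to 26).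

**Step 13 (key step).** The most likely failure is a cycloaddition that is too slow, because an electron-rich dialkoxypyrone and an unactivated vinyl group are poorly matched. At the temperature then needed, dihydroarene 19 may isomerise by 1,5-hydrogen shifts and aromatise by loss of methanol or by opening of ring B instead of by dehydrogenation, or C2 may epimerise before ring closure. Over-oxidation of the C2–C3 bond by the quinone is a lesser risk. The fallback sets out from 17 and activates the dienophile. Cross-metathesis with phenyl vinyl sulfone (second-generation Hoveyda–Grubbs catalyst (H2IMes)Cl2Ru=CH(C6H4-2-OiPr), CH2Cl2, 40 °C) should give methyl (2S,3R,4E)-5-(benzenesulfonyl)-3-{[(tert-butyldimethylsilyl)oxy]methyl}-2-[(6-{3-[(tert-butyldimethylsilyl)oxy]propyl}-4-methoxy-2-oxo-2H-pyran-3-yl)oxy]pent-4-enoate F1. The electron-poor alkene and the donor-substituted pyrone are then a normal-demand pair, and the same two bonds should form in toluene at about 110 °C. After loss of CO2 the sulfonyl group on C4 leaves with the hydrogen on C3a as benzenesulfinic acid, so the arene forms without an oxidant. The fallback returns to the route at 20.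

**Step 15.** The chelate may not form at the weakly basic aryl ether oxygen, or TiCl4 may sit on the O1/methoxy pair and leave the ketone to react through an open, dipole-controlled arrangement; that would erode or reverse the facial selectivity at C1'. Loss of a silyl ether to the Lewis acid is a second risk. The fallback exchanges the roles of the two carbon nucleophiles, so that the open-chain preference that spoils the main step becomes the productive one. It sets out from 20, which is converted into 21 as in step 14, this time with isolation. Allylmagnesium bromide at −78 °C should give 1-[(2S,3R)-3-{[(tert-butyldimethylsilyl)oxy]methyl}-5-{3-[(tert-butyldimethylsilyl)oxy]propyl}-7-methoxy-2,3-dihydro-1-benzofuran-2-yl]but-3-en-1-one F2, handled cold to avoid conjugation of the alkene. Addition of but-3-enylmagnesium bromide premixed with CeCl3 in THF (non-chelating, low basicity) then places the butenyl arm on the face that the allyl group would take without chelation. The fallback returns at 23.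

**Step 12.** Displacement at a beta-branched carbinol may be slow, so that elimination of the activated alcohol to a dienoate or alkylation of the azodicarboxylate-derived hydrazide competes. The fallback separates activation from displacement. It sets out from 16, which with Tf2O and 2,6-lutidine at −78 °C should give methyl (2R,3R)-3-{[(tert-butyldimethylsilyl)oxy]methyl}-2-{[(trifluoromethyl)sulfonyl]oxy}pent-4-enoate F3. The potassium salt of 7 (K2CO3, 18-crown-6, MeCN, −20 °C) should displace the triflate with the same inversion. The fallback returns at 17.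

**Step 4.** Protodeboronation of the alpha-boryl lactone 6 or hydrolytic opening of the pyrone in the basic oxidation may consume the material. The fallback replaces boron oxidation by C–O cross-coupling with a hydroxide surrogate. It sets out from 5, which with (E)-benzaldoxime, Cs2CO3 and Pd2(dba)3/tBuBrettPhos in dioxane should give (E)-benzaldehyde O-(6-{3-[(tert-butyldimethylsilyl)oxy]propyl}-4-methoxy-2-oxo-2H-pyran-3-yl)oxime F4. Under the same base F4 fragments to the pyronolate and benzonitrile. The fallback returns at 7.

**Step 18.** Opening at C3' through the minor half-chair, or capture of the activated epoxide by a freshly unmasked primary hydroxyl instead of the solvent, would give isomers that are hard to separate from a polar tetraol. The fallback separates the two events and opens the epoxide without acid. It sets out from 25, which with NaOMe in MeOH at 60 °C (pure SN2, trans-diaxial, silyl ethers retained) should give (1S,3S,4S)-1-[(2S,3R)-3-{[(tert-butyldimethylsilyl)oxy]methyl}-5-{3-[(tert-butyldimethylsilyl)oxy]propyl}-7-methoxy-2,3-dihydro-1-benzofuran-2-yl]-4-methoxycyclohexane-1,3-diol F5. F5 can be purified as a lipophilic compound and then desilylated with Bu4NF in THF. The fallback returns at 26.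

## Further compounds

F1 | step 13 | methyl (2S,3R,4E)-5-(benzenesulfonyl)-3-{[(tert-butyldimethylsilyl)oxy]methyl}-2-[(6-{3-[(tert-butyldimethylsilyl)oxy]propyl}-4-methoxy-2-oxo-2H-pyran-3-yl)oxy]pent-4-enoate | O=c1oc(CCCO[Si](C)(C)C(C)(C)C)cc(OC)c1O[C@H](C(=O)OC)[C@@H](CO[Si](C)(C)C(C)(C)C)/C=C/S(=O)(=O)c1ccccc1
F2 | step 15 | 1-[(2S,3R)-3-{[(tert-butyldimethylsilyl)oxy]methyl}-5-{3-[(tert-butyldimethylsilyl)oxy]propyl}-7-methoxy-2,3-dihydro-1-benzofuran-2-yl]but-3-en-1-one | COc1cc(CCCO[Si](C)(C)C(C)(C)C)cc2c1O[C@H](C(=O)CC=C)[C@H]2CO[Si](C)(C)C(C)(C)C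
F3 | step 12 | methyl (2R,3R)-3-{[(tert-butyldimethylsilyl)oxy]methyl}-2-{[(trifluoromethyl)sulfonyl]oxy}pent-4-enoate | FC(F)(F)S(=O)(=O)O[C@@H](C(=O)OC)[C@@H](CO[Si](C)(C)C(C)(C)C)C=C
F4 | step 4 | (E)-benzaldehyde O-(6-{3-[(tert-butyldimethylsilyl)oxy]propyl}-4-methoxy-2-oxo-2H-pyran-3-yl)oxime | COc1cc(CCCO[Si](C)(C)C(C)(C)C)oc(=O)c1O/N=C/c1ccccc1
F5 | step 18 | (1S,3S,4S)-1-[(2S,3R)-3-{[(tert-butyldimethylsilyl)oxy]methyl}-5-{3-[(tert-butyldimethylsilyl)oxy]propyl}-7-methoxy-2,3-dihydro-1-benzofuran-2-yl]-4-methoxycyclohexane-1,3-diol | COc1cc(CCCO[Si](C)(C)C(C)(C)C)cc2c1O[C@H]([C@]1(O)CC[C@H](OC)[C@@H](O)C1)[C@H]2CO[Si](C)(C)C(C)(C)C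
A1 | alternative 1 | (2R,5S)-2-tert-butyl-1,3-dioxaspiro[4.5]dec-7-en-4-one | O=C1O[C@H](C(C)(C)C)O[C@]12CCC=CC2
A2 | alternative 1 | (2R)-2-tert-butyl-5-methylidene-1,3-dioxolan-4-one | O=C1O[C@H](C(C)(C)C)OC1=C
A3 | alternative 1 | buta-1,3-diene | C=CC=C
A4 | alternative 2 | methyl cis-2,3-dihydro-1-benzofuran-3-carboxylate with 7-methoxy, 5-(3-methoxy-3-oxopropyl) and, at C2, ring C as its 1'-O-triethylsilyl, 3'-O-tert-butyldimethylsilyl, 4'-O-methyl derivative | COc1cc(CCC(=O)OC)cc2c1O[C@H]([C@]1(O[Si](CC)(CC)CC)CC[C@H](OC)[C@@H](O[Si](C)(C)C(C)(C)C)C1)[C@@H]2C(=O)OC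
A5 | alternative 2 | methyl 2-diazo-2-aryl acetate in which the aryl group carries 3-methoxy, 5-(3-methoxy-3-oxopropyl) and a 2-O-CH2 ether to the protected ring C carbinol carbon | COC(=O)C(=[N+]=[N-])c1cc(CCC(=O)OC)cc(OC)c1OC[C@]1(O[Si](CC)(CC)CC)CC[C@H](OC)[C@@H](O[Si](C)(C)C(C)(C)C)C1
A6 | alternative 3 | trans-2-(cyclohex-1-enyl)-3-(silyloxymethyl)-2,3-dihydro-1-benzofuran with 7-methoxy, 5-(3-silyloxypropyl) and 3'-hydroxy-4'-methoxy groups | COc1cc(CCCO[Si](C)(C)C(C)(C)C)cc2c1O[C@H](C1=CC[C@H](OC)[C@@H](O)C1)[C@H]2CO[Si](C)(C)C(C)(C)C
A7 | alternative 3 | 4-{3-[(tert-butyldimethylsilyl)oxy]propyl}-2-iodo-6-methoxyphenol | COc1cc(CCCO[Si](C)(C)C(C)(C)C)cc(I)c1O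
A8 | alternative 3 | (1S,6S)-3-[(1E)-3-{[tert-butyl(dimethyl)silyl]oxy}prop-1-en-1-yl]-6-methoxycyclohex-3-en-1-ol | CC(C)(C)[Si](C)(C)OC/C=C/C1=CC[C@H](OC)[C@@H](O)C1
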